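In ring A the bromines at C3 and C5 are ortho and para to the ether oxygen on C2 and both meta to the hydroxyl on C1; in ring C the bromines at C2 and C4 are ortho and para to the ether oxygen on C1. All four can therefore be placed by the ether oxygens once the hydroxyl is masked as a sulfonate.
Last disconnection: the S–O bond of a methanesulfonate on the ring A oxygen. Before it, the four C–Br bonds of rings A and C are cut together, which leads to bis-ether 12 with tribromo ring B and bare rings A and C.
12 comes from phenol 11, made by Dakin oxidation of aldehyde 9. 9 comes from phenol 7 and 2-fluorobenzaldehyde by fluoride displacement (ring A–O–ring B bond).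
7 comes from 4,5,6-tribromoguaiacol 4 by O-phenylation with diphenyliodonium triflate (ring C–O–ring B bond) and O-demethylation; 4 comes from guaiacol and bromine.
No ring is formed and the target has no stereocentre. Order: ring B is brominated, ring C and then ring A are attached, four bromines are added, the hydroxyl is unmasked.

Key step: step 7

Remark: the third bromine of guaiacol is taken to enter C5, para to the methoxy group, so that the tribromide is the 4,5,6-isomer, with the hydroxyl next to a bromine and the methoxy group next to the remaining C–H.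

Step 1
Reactants: 1 guaiacol (2-methoxyphenol)
Product: 4 2,3,4-tribromo-6-methoxyphenol (4,5,6-tribromoguaiacol), via 4-bromoguaiacol 2 (not isolated), via 4,6-dibromoguaiacol 3 (not isolated)
Conditions: Br2 (3.1 equiv), AcOH, 15 °C to rt
Reagents that add atoms: bromine (Br2), BrBr
Why: Electrophilic aromatic bromination in which the hydroxyl group directs the first two bromines to its para and ortho carbons and the methoxy group directs the third to its para carbon, while the last C–H, meta to the hydroxyl on a ring with three bromines, should resist a fourth substitution at room temperature.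

Step 2
Reactants: 4 2,3,4-tribromo-6-methoxyphenol; 5 diphenyliodonium triflate
Product: 6 1,2,3-tribromo-5-methoxy-4-phenoxybenzene
Conditions: t-BuOK, THF, 0 °C to 40 °C
Reagents that add atoms: none
Why: O-arylation of a phenoxide with a diaryliodonium salt (ligand coupling at trivalent iodine), which needs no transition metal, so the three C–Br bonds are not touched, and which accepts phenoxides with two ortho substituents.

Step 3
Reactants: 6 1,2,3-tribromo-5-methoxy-4-phenoxybenzene
Product: 7 3,4,5-tribromo-2-phenoxyphenol
Conditions: BBr3, CH2Cl2, −78 °C to rt; then H2O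
Reagents that add atoms: none
Why: Lewis acid cleavage of an aryl methyl ether with BBr3 (bromide attacks the methyl group of the boron–oxygen adduct and water then hydrolyses the O–B bond), which leaves diaryl ether and C–Br bonds intact.

Step 4
Reactants: 7 3,4,5-tribromo-2-phenoxyphenol; 8 2-fluorobenzaldehyde
Product: 9 2-(3,4,5-tribromo-2-phenoxyphenoxy)benzaldehyde
Conditions: K2CO3, DMAc, 130 °C
Reagents that add atoms: none
Why: Nucleophilic aromatic substitution by addition–elimination, in which the phenoxide displaces fluoride ortho to the formyl group, the only activated leaving group present, while the phenoxy and bromo substituents are inert to carbonate base.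

Step 5
Reactants: 9 2-(3,4,5-tribromo-2-phenoxyphenoxy)benzaldehyde
Product: 11 2-(3,4,5-tribromo-2-phenoxyphenoxy)phenol, via aryl formate 10 (not isolated)
Conditions: mCPBA, CH2Cl2, rt; aq. NaHCO3 wash; then MeOH, Et3N (cat.), rt
Reagents that add atoms: 3-chloroperoxybenzoic acid (mCPBA), OOC(=O)c1cccc(Cl)c1
Why: Dakin-type Baeyer–Villiger oxidation, in which the 2-aryloxyphenyl group migrates to oxygen in the peracid adduct to give formate 10, followed by amine-catalysed transesterification of the formate with methanol.

Step 6
Reactants: 11 2-(3,4,5-tribromo-2-phenoxyphenoxy)phenol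
Product: 12 2-(3,4,5-tribromo-2-phenoxyphenoxy)phenyl methanesulfonate
Conditions: MsCl, Et3N, CH2Cl2, 0 °C
Reagents that add atoms: methanesulfonyl chloride (MsCl), CS(=O)(=O)Cl
Why: Sulfonylation of a phenol with methanesulfonyl chloride and triethylamine, a routine esterification that turns the hydroxyl oxygen into a poor electron donor for step 7.

Step 7
Reactants: 12 2-(3,4,5-tribromo-2-phenoxyphenoxy)phenyl methanesulfonate
Product: 16 3,5-dibromo-2-[3,4,5-tribromo-2-(2,4-dibromophenoxy)phenoxy]phenyl methanesulfonate, via tetrabromide 13 (not isolated), via pentabromide 14 (not isolated), via hexabromide 15 (not isolated)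
Conditions: Br2 (4.05 equiv, last equivalent added slowly), FeBr3 (5 mol %), ClCH2CH2Cl, 0 °C to 60 °C, dark
Reagents that add atoms: bromine (Br2), BrBr
Why: Each of the four C–Br bonds forms by electrophilic aromatic substitution, in which Br2 polarised by FeBr3 attacks a carbon ortho or para to a diaryl ether oxygen and the arenium ion is stabilised by that oxygen's lone pair before loss of a proton; the Lewis acid is needed because, once ring C carries its para bromine (13), every further site is no more reactive than benzene and Br2 alone in buffered acetic acid should stall. The closest known reactions are the iron-catalysed bromination of diphenyl ether to its 2,2',4,4'-tetrabromide and the bromination of 2-alkoxyphenyl sulfonates and acylates para to the alkoxy group. No ring is closed and no stereocentre is formed. The selectivity needed is ring C C4 then C2, ring A C5 then C3, and no attack at ring A C4 or C6, at ring B C6 or at a third carbon of ring C: on ring A the sulfonyl group ties up the lone pairs of the C1 oxygen, so the C2 ether oxygen is the only strong donor and C4 and C6 are meta to it, while ring B C6–H sits on a ring that already bears three bromines. The expected order is 13 (ring C C4), 14 (ring A C5), 15 (ring C C2) and last ring A C3, the slowest substitution because that carbon is meta to both the sulfonate and the C5 bromine and next to the bulky ring B oxygen. Exact stoichiometry, slow addition of the last equivalent at the lowest temperature that sustains conversion, and chromatographic monitoring should stop the reaction at seven bromines.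

Step 8
Reactants: 16 3,5-dibromo-2-[3,4,5-tribromo-2-(2,4-dibromophenoxy)phenoxy]phenyl methanesulfonate
Product: 17 bromoiesol A (3,5-dibromo-2-[3,4,5-tribromo-2-(2,4-dibromophenoxy)phenoxy]phenol)
Conditions: KOH, MeOH/THF/H2O, 50 °C; then 1 M HCl
Reagents that add atoms: none
Why: Hydroxide cleavage of an aryl methanesulfonate at sulfur, helped by the electron-poor dibromophenoxide leaving group, at a temperature too low for displacement of aryl bromides or for ring closure of the ortho-aryloxyphenoxide onto ring B.

Compound list
1 | guaiacol (2-methoxyphenol) | COc1ccccc1O | starting material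
2 | 4-bromo-2-methoxyphenol (4-bromoguaiacol; not isolated) | COc1cc(Br)ccc1O | intermediate
3 | 2,4-dibromo-6-methoxyphenol (4,6-dibromoguaiacol; not isolated) | COc1cc(Br)cc(Br)c1O | intermediate
4 | 2,3,4-tribromo-6-methoxyphenol (4,5,6-tribromoguaiacol) | COc1cc(Br)c(Br)c(Br)c1O | intermediate
5 | diphenyliodonium triflate | c1ccc([I+]c2ccccc2)cc1.[O-]S(=O)(=O)C(F)(F)F | starting material
6 | 1,2,3-tribromo-5-methoxy-4-phenoxybenzene | COc1cc(Br)c(Br)c(Br)c1Oc1ccccc1 | intermediate
7 | 3,4,5-tribromo-2-phenoxyphenol | Oc1cc(Br)c(Br)c(Br)c1Oc1ccccc1 | intermediate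
8 | 2-fluorobenzaldehyde | O=Cc1ccccc1F | starting material
9 | 2-(3,4,5-tribromo-2-phenoxyphenoxy)benzaldehyde | O=Cc1ccccc1Oc1cc(Br)c(Br)c(Br)c1Oc1ccccc1 | intermediate
10 | 2-(3,4,5-tribromo-2-phenoxyphenoxy)phenyl formate (not isolated) | O=COc1ccccc1Oc1cc(Br)c(Br)c(Br)c1Oc1ccccc1 | intermediate
11 | 2-(3,4,5-tribromo-2-phenoxyphenoxy)phenol | Oc1ccccc1Oc1cc(Br)c(Br)c(Br)c1Oc1ccccc1 | intermediate
12 | 2-(3,4,5-tribromo-2-phenoxyphenoxy)phenyl methanesulfonate | CS(=O)(=O)Oc1ccccc1Oc1cc(Br)c(Br)c(Br)c1Oc1ccccc1 | intermediate
13 | 2-[3,4,5-tribromo-2-(4-bromophenoxy)phenoxy]phenyl methanesulfonate (tetrabromide; not isolated) | CS(=O)(=O)Oc1ccccc1Oc1cc(Br)c(Br)c(Br)c1Oc1ccc(Br)cc1 | intermediate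
14 | 5-bromo-2-[3,4,5-tribromo-2-(4-bromophenoxy)phenoxy]phenyl methanesulfonate (pentabromide; not isolated) | CS(=O)(=O)Oc1cc(Br)ccc1Oc1cc(Br)c(Br)c(Br)c1Oc1ccc(Br)cc1 | intermediate
15 | 5-bromo-2-[3,4,5-tribromo-2-(2,4-dibromophenoxy)phenoxy]phenyl methanesulfonate (hexabromide; not isolated) | CS(=O)(=O)Oc1cc(Br)ccc1Oc1cc(Br)c(Br)c(Br)c1Oc1ccc(Br)cc1Br | intermediate
16 | 3,5-dibromo-2-[3,4,5-tribromo-2-(2,4-dibromophenoxy)phenoxy]phenyl methanesulfonate | CS(=O)(=O)Oc1cc(Br)cc(Br)c1Oc1cc(Br)c(Br)c(Br)c1Oc1ccc(Br)cc1Br | intermediate
17 | bromoiesol A, 3,5-dibromo-2-[3,4,5-tribromo-2-(2,4-dibromophenoxy)phenoxy]phenol | Oc1cc(Br)cc(Br)c1Oc1cc(Br)c(Br)c(Br)c1Oc1ccc(Br)cc1Br | target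

Total step count: 8
Longest linear sequence: 8 steps (guaiacol 1 to bromoiesol A 17)

Steps most likely to fail

Step 7. Positional control may be lost in the fourth bromination. Attack at ring A C4 (para to the sulfonate oxygen and ortho to the C5 bromine), a third substitution of ring C, or attack at ring B C6 may compete with the slow substitution at ring A C3, and the reaction may also stop short of seven bromines. The fallback sets out from 6 and places the ring A bromines before the ether bond is made. Ring C alone is brominated at that stage (Br2, 2.05 equiv, FeBr3 cat., CH2Cl2), where the only ring B C–H lies between the methoxy group and a bromine on a ring with three bromines. This should pass through 1,2,3-tribromo-4-(4-bromophenoxy)-5-methoxybenzene F1 to 1,2,3-tribromo-4-(2,4-dibromophenoxy)-5-methoxybenzene F2. BBr3 should then give 3,4,5-tribromo-2-(2,4-dibromophenoxy)phenol F3. Fluoride displacement on purchased 3,5-dibromo-2-fluorobenzaldehyde (K2CO3, DMAc) brings in ring A with both bromines in place as 3,5-dibromo-2-[3,4,5-tribromo-2-(2,4-dibromophenoxy)phenoxy]benzaldehyde F4. Dakin oxidation (mCPBA, then MeOH with Et3N) through 3,5-dibromo-2-[3,4,5-tribromo-2-(2,4-dibromophenoxy)phenoxy]phenyl formate F5 comes back to the route at the target 17.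

Step 5. Hydride may migrate in place of the aryl group in the peracid adduct, leading to the carboxylic acid, because the tribromo ring makes the aryloxy oxygen a weaker donor toward the migrating ring. The fallback sets out from 7 and uses a methyl ketone, in which only aryl or methyl can migrate and aryl migrates far more readily. Fluoride displacement on 2'-fluoroacetophenone (K2CO3, DMAc, 130 °C) should give 1-[2-(3,4,5-tribromo-2-phenoxyphenoxy)phenyl]ethanone F6. Baeyer–Villiger oxidation (mCPBA, CF3CO2H cat., CH2Cl2) should give 2-(3,4,5-tribromo-2-phenoxyphenoxy)phenyl acetate F7. Methanolysis (K2CO3, MeOH) comes back to the route at phenol 11.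

Step 4. Fluoride displacement by the weakly nucleophilic, ortho-substituted tribromophenoxide may be slow, and the aldehyde may degrade under base at the temperature required. The fallback sets out from 7 and forms the ring A–O bond by oxidative copper coupling. Chan–Lam coupling with 2-methoxyphenylboronic acid (Cu(OAc)2, pyridine, 4 Å molecular sieves, air, CH2Cl2, rt), which leaves aryl bromides alone, should give 1,2,3-tribromo-5-(2-methoxyphenoxy)-4-phenoxybenzene F8. Cleavage of its methyl ether with BBr3 comes back to the route at phenol 11, so that steps 4 and 5 are both bypassed.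

Further compounds
F1 | step 7 | 1,2,3-tribromo-4-(4-bromophenoxy)-5-methoxybenzene | COc1cc(Br)c(Br)c(Br)c1Oc1ccc(Br)cc1
F2 | step 7 | 1,2,3-tribromo-4-(2,4-dibromophenoxy)-5-methoxybenzene | COc1cc(Br)c(Br)c(Br)c1Oc1ccc(Br)cc1Br
F3 | step 7 | 3,4,5-tribromo-2-(2,4-dibromophenoxy)phenol | Oc1cc(Br)c(Br)c(Br)c1Oc1ccc(Br)cc1Br
F4 | step 7 | 3,5-dibromo-2-[3,4,5-tribromo-2-(2,4-dibromophenoxy)phenoxy]benzaldehyde | O=Cc1cc(Br)cc(Br)c1Oc1cc(Br)c(Br)c(Br)c1Oc1ccc(Br)cc1Br
F5 | step 7 | 3,5-dibromo-2-[3,4,5-tribromo-2-(2,4-dibromophenoxy)phenoxy]phenyl formate | O=COc1cc(Br)cc(Br)c1Oc1cc(Br)c(Br)c(Br)c1Oc1ccc(Br)cc1Br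
F6 | step 5 | 1-[2-(3,4,5-tribromo-2-phenoxyphenoxy)phenyl]ethanone | CC(=O)c1ccccc1Oc1cc(Br)c(Br)c(Br)c1Oc1ccccc1
F7 | step 5 | 2-(3,4,5-tribromo-2-phenoxyphenoxy)phenyl acetate | CC(=O)Oc1ccccc1Oc1cc(Br)c(Br)c(Br)c1Oc1ccccc1
F8 | step 4 | 1,2,3-tribromo-5-(2-methoxyphenoxy)-4-phenoxybenzene | COc1ccccc1Oc1cc(Br)c(Br)c(Br)c1Oc1ccccc1
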